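**Assumption:** 5,7-dihydroxychromone, (R)-t-BuPyOx, phenylboronic acid and salicyl alcohol are treated as catalogue items. The target's single stereocentre (C2) is S, and it is set inside the route, not bought.

## Retrosynthetic overview
1. Dichamanetin ⇒ (S)-pinocembrin + 2 × salicyl alcohol: double ortho-hydroxybenzylation at C6 and C8 (ZnCl2, o-quinone-methide-type Friedel–Crafts), done last.
2. (S)-Pinocembrin ⇒ its 5,7-diacetate ⇒ 5,7-diacetoxychromone + PhB(OH)2: Pd/(R)-t-BuPyOx asymmetric conjugate addition sets C2.
3. 5,7-Diacetoxychromone ⇒ commercial 5,7-dihydroxychromone + Ac2O.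
4. Rings: the benzopyranone bicycle is bought intact and no ring is formed; the C2-phenyl ring is appended first, then the two 2-hydroxybenzyl rings.

## Route

**Step 1**
Reactants: 1, 5,7-dihydroxychromone (5,7-dihydroxy-4H-chromen-4-one); 2, acetic anhydride
Product: 3, 5,7-diacetoxychromone (4-oxo-4H-chromene-5,7-diyl diacetate)
Conditions: Ac2O (3 equiv), pyridine, DMAP (cat.), CH2Cl2, 0 °C → rt
Reagents that add atoms: acetic anhydride, CC(=O)OC(C)=O
Why: DMAP-catalysed O-acylation caps both phenols (including the chelated 5-OH), which makes the chromone soluble and keeps the enone electron-poor for the conjugate addition.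

**Step 2**
Reactants: 3, 5,7-diacetoxychromone; 4, phenylboronic acid
Product: 5, (S)-5,7-diacetoxyflavanone ((2S)-4-oxo-2-phenylchroman-5,7-diyl diacetate)
Conditions: PhB(OH)2 (2 equiv), Pd(OCOCF3)2 (5 mol %), (R)-t-BuPyOx (6 mol %), NH4PF6 (30 mol %), H2O (5 equiv), ClCH2CH2Cl, 60 °C
Reagents that add atoms: phenylboronic acid, OB(O)c1ccccc1
Why: Pd(II)-catalysed asymmetric conjugate addition of an arylboronic acid to a chromone (Hayashi–Miyaura-type 1,4-addition with a PyOx ligand), in which the ligand's t-Bu group blocks one enone face, so the (R)-ligand should give (S) at C2 — the mirror of the (S)-ligand → (R)-flavanone outcome as I recall it, to be confirmed by chiral HPLC and by rotation after step 3 (natural (S)-pinocembrin is levorotatory).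

**Step 3**
Reactants: 5, (S)-5,7-diacetoxyflavanone
Product: 6, (S)-pinocembrin ((2S)-5,7-dihydroxy-2-phenylchroman-4-one)
Conditions: HCl (about 1.25 M, from AcCl) in MeOH, rt
Reagents that add atoms: none
Why: Acid-catalysed transesterification removes the aryl acetates while avoiding the basic conditions under which flavanones racemise by retro-oxa-Michael opening to the chalcone, so C2 is untouched.

**Step 4**
Reactants: 6, (S)-pinocembrin; 7, 2-hydroxybenzyl alcohol (salicyl alcohol)
Product: 8, dichamanetin ((2S)-5,7-dihydroxy-6,8-bis(2-hydroxybenzyl)-2-phenylchroman-4-one)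
Conditions: salicyl alcohol (2.5 equiv, added in portions), anhydrous ZnCl2 (about 3 equiv), 1,4-dioxane, reflux; chromatographic separation from mono-benzylated products
Reagents that add atoms: 2-hydroxybenzyl alcohol, OCc1ccccc1O (two equivalents incorporated, each losing water)
Why: ZnCl2 ionises the salicyl alcohol to an o-quinone-methide/benzyl-cation equivalent that undergoes Friedel–Crafts alkylation at C6 and C8, the only two free and strongly activated positions of the phloroglucinol-type A ring, without touching C2.

## Compound list
1 | 5,7-dihydroxychromone | O=c1ccoc2cc(O)cc(O)c12 | starting material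
2 | acetic anhydride | CC(=O)OC(C)=O | starting material
3 | 5,7-diacetoxychromone | O=c1ccoc2cc(OC(C)=O)cc(OC(C)=O)c12 | intermediate
4 | phenylboronic acid | OB(O)c1ccccc1 | starting material
5 | (S)-5,7-diacetoxyflavanone | O=C1C[C@@H](c2ccccc2)Oc2cc(OC(C)=O)cc(OC(C)=O)c21 | intermediate
6 | (S)-pinocembrin | O=C1C[C@@H](c2ccccc2)Oc2cc(O)cc(O)c21 | intermediate
7 | 2-hydroxybenzyl alcohol (salicyl alcohol) | OCc1ccccc1O | starting material
8 | dichamanetin | O=C1C[C@@H](c2ccccc2)Oc2c(Cc3ccccc3O)c(O)c(Cc3ccccc3O)c(O)c21 | target

## Summary
Total step count: 4. Longest linear sequence: 4.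

Steps most likely to fail:
1. **Step 2** (reactivity and ee of the conjugate addition on a 5,7-dioxygenated chromone, possible ring-opening to chalcone, and the assumed sense of induction). Fallback: form the C2–O bond instead of the C2–aryl bond — open (S)-styrene oxide with a lithiated dithiane of a protected 2-hydroxy-4,6-dioxygenated benzaldehyde, then close the ring by intramolecular Mitsunobu reaction with inversion and unmask the ketone to give (S)-pinocembrin.
2. **Step 4** (mono/bis/over-benzylation mixtures, salicyl alcohol self-condensation, and possible loss of ee under ZnCl2 and heat). Fallback: reverse the order — hydroxybenzylate achiral 5,7-dihydroxychromone at C6 and C8 first, peracetylate, then run the asymmetric Pd conjugate addition and deacetylate, so the stereocentre never sees the Lewis acid.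
3. **Step 3** (incomplete deacetylation or partial racemisation). Fallback: change the protecting-group strategy — leave the chelated 5-OH free and protect only the 7-OH as a TIPS ether, then remove it after the conjugate addition with HF·pyridine or AcOH-buffered TBAF.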